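**Retrosynthetic overview**

- The target is the diaryl ether of two coumarins. The last step is a BBr3 demethylation of 25, and ring C comes from a Pd(OAc)2/propiolate annulation on the 4-aryloxyresorcinol 22.
- The strategy rests on benzo ring A of the 7-hydroxycoumarin half: oxygens on C7 and C8a in a 1,3 relation across C8–H, and the ether oxygen on C6. These map onto the ring oxygen, lactone carbonyl, 6-methyl and 5-aryloxy group of a 2-pyranone-3-carboxylate, so ring A comes from pyranone 17 by ethoxide opening and Claisen reclosure (bond C8–C8a).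
- Pyranone 17 comes from the enaminone of aryloxyacetone 12 and diethyl malonate. Ketone 12 comes from 5-hydroxy-6,7-dimethoxycoumarin 10 and chloroacetone, so the diaryl ether oxygen is set by a phenol alkylation.
- Coumarin 10 comes from 2-hydroxy-3,4-dimethoxybenzaldehyde 1, whose phenol becomes O5: MOM protection, directed lithiation/oxidation for the C8a oxygen, Wittig lactonisation.
- Ring order: B (from 1), D (step 3), pyranone (step 7), A (step 8), C (step 10).

Key step: step 8

Remark: the target has no stereocentre; coumarin numbering is used for both halves, with A/C the benzo and lactone rings of the 6-aryloxy-7-hydroxycoumarin and B/D those of the 5-aryloxy-6,7-dihydroxycoumarin.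

**Route**

Step 1
Reactants: 1 2-hydroxy-3,4-dimethoxybenzaldehyde
Product: 2 3,4-dimethoxy-2-(methoxymethoxy)benzaldehyde
Conditions: MOMCl, K2CO3, acetone, 0 °C → rt
Reagents that add atoms: chloromethyl methyl ether (MOMCl), COCCl
Why: Williamson-type O-alkylation of the phenoxide by the reactive chloromethyl ether masks the future ether oxygen O5 as an acetal that tolerates organolithium reagents.

Step 2
Reactants: 2 3,4-dimethoxy-2-(methoxymethoxy)benzaldehyde
Product: 6 6-hydroxy-3,4-dimethoxy-2-(methoxymethoxy)benzaldehyde, via lithium amino alkoxide 3 (not isolated), via aryllithium 4 (not isolated), via aryl trimethoxyborate 5 (not isolated)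
Conditions: Me2NCH2CH2N(Me)Li (from the diamine and n-BuLi, 1.1 equiv), THF, −20 °C; n-BuLi (3 equiv), −20 °C; B(OMe)3, −78 °C → rt; AcOH, 30% H2O2, 0 °C
Reagents that add atoms: hydrogen peroxide, OO
Why: Directed ortho-metalation through an in situ α-amino alkoxide, in which the chelating diamine arm steers n-BuLi to C6, the only free position ortho to the masked formyl group (C2 is blocked by the MOM ether, C5 is activated by one methoxy group only), followed by borylation and C–B oxidation to install the future lactone oxygen O8a.

Step 3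
Reactants: 6 6-hydroxy-3,4-dimethoxy-2-(methoxymethoxy)benzaldehyde; 7 ethyl (triphenylphosphoranylidene)acetate
Product: 9 6,7-dimethoxy-5-(methoxymethoxy)-2H-chromen-2-one, via (E)-cinnamate ester 8 (not isolated)
Conditions: PhNEt2, reflux
Reagents that add atoms: ethyl (triphenylphosphoranylidene)acetate (7), CCOC(=O)C=P(c1ccccc1)(c1ccccc1)c1ccccc1
Why: Wittig olefination by the stabilised ylide, then thermal E to Z isomerisation and lactonisation in hot N,N-diethylaniline, closes ring D on the only free phenol, so the MOM-protected oxygen ends unambiguously at C5.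

Step 4
Reactants: 9 6,7-dimethoxy-5-(methoxymethoxy)-2H-chromen-2-one
Product: 10 5-hydroxy-6,7-dimethoxy-2H-chromen-2-one
Conditions: HCl (3 M aq, cat.), MeOH, 50 °C
Reagents that add atoms: none
Why: Acid-catalysed acetal exchange with methanol removes the MOM group, while the lactone of ring D and the aryl methyl ethers are inert to dilute HCl.

Step 5
Reactants: 10 5-hydroxy-6,7-dimethoxy-2H-chromen-2-one; 11 chloroacetone
Product: 12 6,7-dimethoxy-5-(2-oxopropoxy)-2H-chromen-2-one
Conditions: K2CO3, KI (cat.), acetone, reflux
Reagents that add atoms: chloroacetone (11), CC(=O)CCl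
Why: Williamson ether synthesis on an α-chloro ketone activated by iodide exchange (Finkelstein) sets the future diaryl ether C–O bond; with no carbonyl group ortho to this oxygen, aldol closure to a benzofuran cannot intervene.

Step 6
Reactants: 12 6,7-dimethoxy-5-(2-oxopropoxy)-2H-chromen-2-one; 13 N,N-dimethylformamide dimethyl acetal
Product: 14 (Z)-5-{[1-(dimethylamino)-3-oxobut-1-en-2-yl]oxy}-6,7-dimethoxy-2H-chromen-2-one
Conditions: Me2NCH(OMe)2 (1.5 equiv), toluene, 100 °C
Reagents that add atoms: N,N-dimethylformamide dimethyl acetal (13), COC(OC)N(C)C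
Why: Aminomethylenation by the amide acetal should occur at the methylene flanked by the ketone and the aryloxy oxygen, the more acidic α-position, and gives a push–pull enaminone under neutral conditions that leave ring D untouched.

Step 7
Reactants: 14 (Z)-5-{[1-(dimethylamino)-3-oxobut-1-en-2-yl]oxy}-6,7-dimethoxy-2H-chromen-2-one; 15 diethyl malonate
Product: 17 ethyl 5-[(6,7-dimethoxy-2-oxo-2H-chromen-5-yl)oxy]-6-methyl-2-oxo-2H-pyran-3-carboxylate, via alkylidenemalonate 16 (not isolated)
Conditions: CH2(CO2Et)2 (3 equiv), AcOH, 110 °C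
Reagents that add atoms: diethyl malonate (15), CCOC(=O)CC(=O)OCC
Why: Knoevenagel-type addition–elimination of diethyl malonate at the aminomethylene carbon in hot acetic acid gives alkylidenemalonate 16, whose dienol lactonises on the cis ester to the 2-pyranone; the acidic medium keeps the product from base-induced rearrangement.

Step 8
Reactants: 17 ethyl 5-[(6,7-dimethoxy-2-oxo-2H-chromen-5-yl)oxy]-6-methyl-2-oxo-2H-pyran-3-carboxylate
Product: 19 ethyl 5-[(6,7-dimethoxy-2-oxo-2H-chromen-5-yl)oxy]-2,4-dihydroxybenzoate, via ring-opened sodium dienolate 18 (not isolated)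
Conditions: NaOEt (1.2 equiv), EtOH, 0 °C → 75 °C; then 1 M HCl, 0 °C
Reagents that add atoms: none
Why: Proposed new method: ethoxide adds to the lactone carbonyl C2 of pyranone 17, the most electrophilic acyl carbon because it is flanked by the 3-ester, and the ring opens to the stabilised dienolate 18, an alkylidenemalonate whose ketone oxygen is the former ring oxygen; proton transfer in ethanol then gives a small equilibrium share of the terminal CH2 enolate of the methyl ketone, which attacks the ester held cis on the alkylidenemalonate. This closure is a 6-exo-trig Claisen (Dieckmann-type) condensation that forms the C8–C8a bond of ring A, and loss of the ethoxide that had added, followed by double enolisation, gives the aromatic resorcylate, so the overall change is an isomerisation that creates no stereocentre. The closest known reaction type is the alkoxide- or hydroxide-induced opening of 2-pyranones followed by aldol or Claisen recyclisation to benzenoid rings, as used to turn pyranone-masked polyketides into resorcylates. Carbon versus oxygen closure is settled by thermodynamics, since O-attack only returns 17 reversibly whereas C-attack is made irreversible by aromatisation and phenoxide formation. Chemoselectivity between the two lactones rests on the base being held as the far more stable anion 18 when about one equivalent is used, and any ring D that opens to the ethyl (Z)-coumarinate should reclose on acidic work-up. The aryl ether oxygen stays on an sp2 carbon of 18 throughout, so aryloxide should not be lost.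

Step 9
Reactants: 19 ethyl 5-[(6,7-dimethoxy-2-oxo-2H-chromen-5-yl)oxy]-2,4-dihydroxybenzoate
Product: 22 5-(2,4-dihydroxyphenoxy)-6,7-dimethoxy-2H-chromen-2-one, via ring-opened tetrasodium salt 20 (not isolated), via resorcylic acid 21 (not isolated)
Conditions: NaOH (2 M aq), EtOH, 70 °C, N2; then 6 M HCl to pH 1, dioxane, 100 °C
Reagents that add atoms: none
Why: Saponification of the salicylate ester (ring D opens to the (Z)-coumarinate in alkali and recloses on acidification) followed by protodecarboxylation of the β-resorcylic acid, which is easy because the ipso carbon is ortho and para to hydroxyl groups.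

Step 10
Reactants: 22 5-(2,4-dihydroxyphenoxy)-6,7-dimethoxy-2H-chromen-2-one; 23 ethyl propiolate
Product: 25 6-[(6,7-dimethoxy-2-oxo-2H-chromen-5-yl)oxy]-7-hydroxy-2H-chromen-2-one, via (Z)-cinnamate ester 24 (not isolated)
Conditions: Pd(OAc)2 (5 mol %), ethyl propiolate (1.5 equiv), CF3CO2H/CH2Cl2 (4:1), rt
Reagents that add atoms: ethyl propiolate (23), CCOC(=O)C#C
Why: Pd(OAc)2-catalysed hydroarylation of the propiolate in CF3CO2H at the ring A carbon para to one hydroxyl and ortho to the other (the future C4a), the Pechmann-type regiochemistry of resorcinol, gives (Z)-cinnamate 24 by trans addition, which lactonises to ring C; ring B has no free phenol and its C8–H is far less nucleophilic.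

Step 11
Reactants: 25 6-[(6,7-dimethoxy-2-oxo-2H-chromen-5-yl)oxy]-7-hydroxy-2H-chromen-2-one
Product: 26 6-[(6,7-dihydroxy-2-oxo-2H-chromen-5-yl)oxy]-7-hydroxy-2H-chromen-2-one
Conditions: BBr3 (8 equiv), CH2Cl2, −78 °C → rt; then MeOH, H2O
Reagents that add atoms: none
Why: Lewis acid cleavage of the two aryl methyl ethers by BBr3 (bromide attacks the methyl group of the boron-bound ether) frees the 6,7-catechol, whereas the diaryl ether and both lactones do not react.

**Compound list**

1 | 2-hydroxy-3,4-dimethoxybenzaldehyde | COc1ccc(C=O)c(O)c1OC | starting material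
2 | 3,4-dimethoxy-2-(methoxymethoxy)benzaldehyde | COCOc1c(C=O)ccc(OC)c1OC | intermediate
3 | lithium {[2-(dimethylamino)ethyl](methyl)amino}[3,4-dimethoxy-2-(methoxymethoxy)phenyl]methanolate (racemic) | [Li+].[O-]C(N(C)CCN(C)C)c1ccc(OC)c(OC)c1OCOC | intermediate
4 | 6-lithio derivative of amino alkoxide 3 (racemic) | [Li+].[O-]C(N(C)CCN(C)C)c1c([Li])cc(OC)c(OC)c1OCOC | intermediate
5 | dilithium aryl(trimethoxy)borate of amino alkoxide 3, boron on C6 (racemic) | [Li+].[Li+].[O-]C(N(C)CCN(C)C)c1c([B-](OC)(OC)OC)cc(OC)c(OC)c1OCOC | intermediate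
6 | 6-hydroxy-3,4-dimethoxy-2-(methoxymethoxy)benzaldehyde | COCOc1c(C=O)c(O)cc(OC)c1OC | intermediate
7 | ethyl (triphenylphosphoranylidene)acetate | CCOC(=O)C=P(c1ccccc1)(c1ccccc1)c1ccccc1 | starting material
8 | ethyl (E)-3-[6-hydroxy-3,4-dimethoxy-2-(methoxymethoxy)phenyl]prop-2-enoate | CCOC(=O)/C=C/c1c(O)cc(OC)c(OC)c1OCOC | intermediate
9 | 6,7-dimethoxy-5-(methoxymethoxy)-2H-chromen-2-one | COCOc1c(OC)c(OC)cc2oc(=O)ccc12 | intermediate
10 | 5-hydroxy-6,7-dimethoxy-2H-chromen-2-one | COc1cc2oc(=O)ccc2c(O)c1OC | intermediate
11 | chloroacetone | CC(=O)CCl | starting material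
12 | 6,7-dimethoxy-5-(2-oxopropoxy)-2H-chromen-2-one | CC(=O)COc1c(OC)c(OC)cc2oc(=O)ccc12 | intermediate
13 | N,N-dimethylformamide dimethyl acetal | COC(OC)N(C)C | starting material
14 | (Z)-5-{[1-(dimethylamino)-3-oxobut-1-en-2-yl]oxy}-6,7-dimethoxy-2H-chromen-2-one (amino group trans to acetyl; the geometry is lost in step 7) | CN(C)/C=C(\Oc1c(OC)c(OC)cc2oc(=O)ccc12)C(C)=O | intermediate
15 | diethyl malonate | CCOC(=O)CC(=O)OCC | starting material
16 | diethyl 2-{2-[(6,7-dimethoxy-2-oxo-2H-chromen-5-yl)oxy]-3-oxobutylidene}malonate (racemic at the aryloxy carbon, which is lost on enolisation) | CCOC(=O)C(C(=O)OCC)=CC(Oc1c(OC)c(OC)cc2oc(=O)ccc12)C(C)=O | intermediate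
17 | ethyl 5-[(6,7-dimethoxy-2-oxo-2H-chromen-5-yl)oxy]-6-methyl-2-oxo-2H-pyran-3-carboxylate | CCOC(=O)c1cc(Oc2c(OC)c(OC)cc3oc(=O)ccc23)c(C)oc1=O | intermediate
18 | sodium (2E)-5,5-bis(ethoxycarbonyl)-3-[(6,7-dimethoxy-2-oxo-2H-chromen-5-yl)oxy]penta-2,4-dien-2-olate (delocalised dienolate) | [Na+].CCOC(=O)C(C(=O)OCC)=C\C(Oc1c(OC)c(OC)cc2oc(=O)ccc12)=C(\C)[O-] | intermediate
19 | ethyl 5-[(6,7-dimethoxy-2-oxo-2H-chromen-5-yl)oxy]-2,4-dihydroxybenzoate | CCOC(=O)c1cc(Oc2c(OC)c(OC)cc3oc(=O)ccc23)c(O)cc1O | intermediate
20 | tetrasodium 5-{2-[(Z)-2-carboxylatoethenyl]-5,6-dimethoxy-3-oxidophenoxy}-2-hydroxy-4-oxidobenzoate | [Na+].[Na+].[Na+].[Na+].[O-]C(=O)/C=C\c1c([O-])cc(OC)c(OC)c1Oc1cc(C([O-])=O)c(O)cc1[O-] | intermediate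
21 | 5-[(6,7-dimethoxy-2-oxo-2H-chromen-5-yl)oxy]-2,4-dihydroxybenzoic acid | OC(=O)c1cc(Oc2c(OC)c(OC)cc3oc(=O)ccc23)c(O)cc1O | intermediate
22 | 5-(2,4-dihydroxyphenoxy)-6,7-dimethoxy-2H-chromen-2-one | COc1cc2oc(=O)ccc2c(Oc2ccc(O)cc2O)c1OC | intermediate
23 | ethyl propiolate | CCOC(=O)C#C | starting material
24 | ethyl (Z)-3-{5-[(6,7-dimethoxy-2-oxo-2H-chromen-5-yl)oxy]-2,4-dihydroxyphenyl}prop-2-enoate | CCOC(=O)/C=C\c1cc(Oc2c(OC)c(OC)cc3oc(=O)ccc23)c(O)cc1O | intermediate
25 | 6-[(6,7-dimethoxy-2-oxo-2H-chromen-5-yl)oxy]-7-hydroxy-2H-chromen-2-one | COc1cc2oc(=O)ccc2c(Oc2cc3ccc(=O)oc3cc2O)c1OC | intermediate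
26 | 6-[(6,7-dihydroxy-2-oxo-2H-chromen-5-yl)oxy]-7-hydroxy-2H-chromen-2-one | O=c1ccc2cc(Oc3c(O)c(O)cc4oc(=O)ccc34)c(O)cc2o1 | target

**Count**

Total steps: 11. Longest linear sequence: 11 steps (1 → 26).

**Steps most likely to fail**

Step 8. The open-chain dienolate may not reach the methyl enolate tautomer fast enough, so that ring opening stays a reversible dead end. Prolonged heating with ethoxide may also isomerise opened ring D to the (E)-cinnamate, which no longer relactonises. Fallback by known chemistry, setting out from 10 and coming back at 22: Chan–Lam coupling of 5-hydroxy-6,7-dimethoxy-2H-chromen-2-one 10 with commercial [2,4-bis(benzyloxy)phenyl]boronic acid (Cu(OAc)2, pyridine, 4 Å molecular sieves, CH2Cl2, air, rt) would give 5-[2,4-bis(benzyloxy)phenoxy]-6,7-dimethoxy-2H-chromen-2-one F1. BCl3 with pentamethylbenzene in CH2Cl2 at −78 °C would then cleave only the benzyl ethers and rejoin the route at 22, from which steps 10 and 11 follow unchanged.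

Step 2. Lithiation may take place ortho to the 4-methoxy group instead of ortho to the masked aldehyde, and the peroxide may over-oxidise the freed aldehyde with loss of the formyl group (Dakin-type). Fallback, setting out from 2 and coming back at 9: Knoevenagel–Doebner condensation of aldehyde 2 with malonic acid (pyridine, piperidine, 90 °C) would give (E)-3-[3,4-dimethoxy-2-(methoxymethoxy)phenyl]prop-2-enoic acid F2. Photocatalytic E to Z isomerisation and oxidative lactonisation onto the single free ortho carbon (riboflavin, O2, MeCN/MeOH, 402 nm light) would then form ring D and rejoin the route at coumarin 9.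

Step 7. Diethyl malonate may be too weak a carbon acid to displace dimethylamine in acetic acid, so that the enaminone is hydrolysed or decomposes before condensation. Fallback, setting out from 12 and coming back at 17: the roles of nucleophile and electrophile are exchanged. The thermodynamic enolate on the aryloxy-bearing carbon of ketone 12 (t-BuOK, THF, −20 °C) is added to diethyl ethoxymethylenemalonate, acetic acid quench gives alkylidenemalonate 16, and p-TsOH in toluene at reflux closes it to pyranone 17. This fallback makes no compound outside the list (F0).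

**Further compounds**

F1 | step 8 | 5-[2,4-bis(benzyloxy)phenoxy]-6,7-dimethoxy-2H-chromen-2-one | COc1cc2oc(=O)ccc2c(Oc2ccc(OCc3ccccc3)cc2OCc2ccccc2)c1OC
F2 | step 2 | (E)-3-[3,4-dimethoxy-2-(methoxymethoxy)phenyl]prop-2-enoic acid | COCOc1c(/C=C/C(O)=O)ccc(OC)c1OC
F0 | step 7 | none | none
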